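**Plan**
- Unit 1 (plain locants) is the flavone whose ring B carries the ether oxygen at C4'. Unit 2 (double-primed locants) is the flavone that bears this oxygen at C8''.
- Enabling feature: ring A of unit 1 is an acylphloroglucinol. C4a carries the acyl carbon C4, oxygens sit on C5, C7 and C8a, only O7 (para to C4a) is methylated, and O5 and O8a are equivalent until ring C closes. This is the C6/C4/C2 oxygen pattern of 4-methoxy-6-methyl-2-pyrone, whose methyl carbon becomes C4a.
- Cuts, latest first: O5''–CH3 and O4'''–benzyl; O1''–C2'' and C2''–C3'' (chalcone); C4''–C4a'' (Fries); O1–C2; C4a–C8a (pyrone opening and Claisen reclosure); C2–C3 and C4–C4a (two acylations of the pyrone side chain); C4'–O (SNAr).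
- Forward: ring A'' and ring B are bought and joined through oxygen, and the pyrone side chain is grown to the triketone. Ring A and then ring C of unit 1 close. Ring C'' is built on the unmasked phenol of ring A'', and ring B'' arrives with the aldehyde.
- The target has no stereocentre. The only geometries on the way (ring-derived 2E enol ether, E-chalcone) disappear on aromatisation.

Key step: step 6

Remark: di- and triketones are drawn and named as keto tautomers although they are largely enolised; connectivity is not affected.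

**Step 1**
Reactants: 1 2-hydroxy-4,6-dimethoxybenzaldehyde
Product: 2 2-(benzyloxy)-4,6-dimethoxybenzaldehyde
Conditions: BnBr, K2CO3, DMF, 60 °C
Reagents that add atoms: benzyl bromide, BrCc1ccccc1
Why: Williamson etherification of the only free phenol marks the oxygen that will become O1'' with a group that hydrogenolysis can later remove in the presence of the methyl ethers.

**Step 2**
Reactants: 2 2-(benzyloxy)-4,6-dimethoxybenzaldehyde
Product: 4 2-(benzyloxy)-4,6-dimethoxyphenol, via aryl formate 3 (not isolated)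
Conditions: mCPBA, CH2Cl2, 0 °C to rt, aq NaHCO3 wash; crude 3, K2CO3 (cat.), MeOH, rt, under N2
Reagents that add atoms: 3-chloroperoxybenzoic acid, O=C(OO)c1cccc(Cl)c1
Why: In this Baeyer–Villiger oxidation (the peracid form of the Dakin reaction) the very electron-rich trialkoxyaryl group migrates in preference to hydrogen, and the formate is then transesterified by methanol under mild base that leaves the ethers alone.

**Step 3**
Reactants: 4 2-(benzyloxy)-4,6-dimethoxyphenol; 5 methyl 4-fluorobenzoate
Product: 6 methyl 4-[2-(benzyloxy)-4,6-dimethoxyphenoxy]benzoate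
Conditions: Cs2CO3, degassed DMSO, 110 °C
Reagents that add atoms: none
Why: This is a nucleophilic aromatic substitution by addition–elimination, in which the para ester stabilises the Meisenheimer adduct, fluoride is the best leaving group for the mechanism, and the loosely paired caesium phenoxide in DMSO offsets the hindrance of the two ortho alkoxy groups.

**Step 4**
Reactants: 7 4-methoxy-6-methyl-2H-pyran-2-one; 8 N-methoxy-N-methylacetamide
Product: 9 4-methoxy-6-(2-oxopropyl)-2H-pyran-2-one
Conditions: LiN(i-Pr)2 (1.1 equiv), THF, −78 °C; 8, −78 to −20 °C; cold 1 M HCl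
Reagents that add atoms: none
Why: The 6-methyl group is the vinylogous α-position of the lactone and is the site deprotonated by LiN(i-Pr)2, and Weinreb acylation stops at the chelated tetrahedral adduct, so the more acidic ketone 9 appears only on quench and can neither consume the anion nor be acylated twice.

**Step 5**
Reactants: 9 4-methoxy-6-(2-oxopropyl)-2H-pyran-2-one; 6 methyl 4-[2-(benzyloxy)-4,6-dimethoxyphenoxy]benzoate
Product: 10 6-(4-{4-[2-(benzyloxy)-4,6-dimethoxyphenoxy]phenyl}-2,4-dioxobutyl)-4-methoxy-2H-pyran-2-one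
Conditions: 9 (1.2 equiv), LiN(i-Pr)2 (3.6 equiv), THF, −78 to −20 °C; 6 (1.0 equiv), −78 °C to rt; cold 1 M HCl to pH 4
Reagents that add atoms: none
Why: In this crossed Claisen condensation of a dianion (γ-acylation as known for β-keto ester and β-diketone dianions) the base first removes the doubly activated CH2 proton and then a CH3 proton, the less stabilised terminal carbanion attacks the non-enolisable ester 6, and the extra base absorbs the acidic proton of the new β-diketone.

**Step 6**
Reactants: 10 6-(4-{4-[2-(benzyloxy)-4,6-dimethoxyphenoxy]phenyl}-2,4-dioxobutyl)-4-methoxy-2H-pyran-2-one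
Product: 12 1-{4-[2-(benzyloxy)-4,6-dimethoxyphenoxy]phenyl}-3-(2,6-dihydroxy-4-methoxyphenyl)propane-1,3-dione, via ring-opened enol ether ester 11 (not isolated)
Conditions: Mg(OMe)2 (5 equiv), MeOH (THF co-solvent), reflux; cold 1 M HCl
Reagents that add atoms: magnesium methoxide, [Mg+2].[O-]C.[O-]C (its methoxide enters 11 and leaves again on ring closure; 12 holds no reagent atom)
Why: Methoxide adds reversibly to the lactone carbonyl and expels the pyrone C6 enolate, a good leaving group because it is conjugated with the side-chain ketone, giving ester 11 in which the ester carbon and the C4 methylene remain cis on C2=C3 (2E by the sequence rules) as they were in the ring. The carbon between C5=O and C7=O of 11 (future C4a), held as a magnesium-chelated enolate, attacks the ester carbonyl C1 (future C8a) in a Dieckmann-type Claisen condensation, a 6-(enolexo)-exo-trig closure, and loss of methoxide followed by tautomerisation makes aromatic ring A irreversibly. The closest known reaction type is the Mg(OMe)2-induced recyclisation of 6-(2-oxoalkyl)-4-methoxy-2-pyrones to 2-acyl-5-methoxyresorcinols, the laboratory counterpart of chalcone-synthase folding. No stereocentre is created, and the pyrone methoxy group ends as the 7-OMe flanked by two free, equivalent hydroxyls. The step needs closure of C6 onto C1 to outrun aldol-type closures (C4 onto C9, C8 onto C3) and dehydration of the 5,7,9-trione to a 4-pyranone. Magnesium ties C7=O and C9=O into an unreactive chelate while activating C6, the enol ether keeps C3 a poor electrophile, the basic medium does not dehydrate, and the cis geometry holds C1 within reach of C6.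

**Step 7**
Reactants: 12 1-{4-[2-(benzyloxy)-4,6-dimethoxyphenoxy]phenyl}-3-(2,6-dihydroxy-4-methoxyphenyl)propane-1,3-dione
Product: 13 2-{4-[2-(benzyloxy)-4,6-dimethoxyphenoxy]phenyl}-5-hydroxy-7-methoxy-4H-chromen-4-one
Conditions: p-TsOH·H2O (10 mol %), toluene, reflux, Dean–Stark
Reagents that add atoms: none
Why: In this acid-catalysed cyclodehydration, the closing stage of the Baker–Venkataraman flavone synthesis, either of the two equivalent phenols adds 6-exo-trig to the aryl ketone and water is lost, so a single flavone forms with the other phenol left as the chelated 5-OH, and an early loss of benzyl would only anticipate step 8.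

**Step 8**
Reactants: 13 2-{4-[2-(benzyloxy)-4,6-dimethoxyphenoxy]phenyl}-5-hydroxy-7-methoxy-4H-chromen-4-one
Product: 14 5-hydroxy-2-[4-(2-hydroxy-4,6-dimethoxyphenoxy)phenyl]-7-methoxy-4H-chromen-4-one
Conditions: H2 (1 atm), 10 % Pd/C, THF–MeOH, rt
Reagents that add atoms: none
Why: Hydrogenolysis of an aryl benzyl ether over Pd/C at atmospheric pressure is much faster than reduction of the chromone C2=C3 bond, which is part of a vinylogous ester, and it frees only the oxygen destined to be O1''.

**Step 9**
Reactants: 14 5-hydroxy-2-[4-(2-hydroxy-4,6-dimethoxyphenoxy)phenyl]-7-methoxy-4H-chromen-4-one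
Product: 16 2-[4-(3-acetyl-2-hydroxy-4,6-dimethoxyphenoxy)phenyl]-5-hydroxy-7-methoxy-4H-chromen-4-one, via aryl acetate 15 (not isolated)
Conditions: Ac2O (1.5 equiv), BF3·OEt2 (6 equiv), 80 °C; then H2O–MeOH, 60 °C
Reagents that add atoms: acetic anhydride, CC(=O)OC(C)=O
Why: O-acetylation and BF3-promoted Fries rearrangement is the standard path from 3,5-dimethoxyphenols to 2-hydroxy-4,6-dimethoxyacetophenones, and it places the acetyl group on the carbon ortho to the phenol rather than on the para carbon between the two methoxy groups because the ortho product is held as a six-membered boron chelate, while ring A of unit 1 is deactivated by its carbonyl group and by boron bound to the 5-OH/C4=O pair.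

**Step 10**
Reactants: 16 2-[4-(3-acetyl-2-hydroxy-4,6-dimethoxyphenoxy)phenyl]-5-hydroxy-7-methoxy-4H-chromen-4-one; 17 4-(benzyloxy)benzaldehyde
Product: 18 2-{4-[3-{(2E)-3-[4-(benzyloxy)phenyl]prop-2-enoyl}-2-hydroxy-4,6-dimethoxyphenoxy]phenyl}-5-hydroxy-7-methoxy-4H-chromen-4-one
Conditions: 17 (1.3 equiv), KOH (50 % aq, 15 equiv), EtOH–THF, rt; 1 M HCl, 0 °C
Reagents that add atoms: none
Why: This Claisen–Schmidt condensation of the only methyl ketone with a non-enolisable aldehyde gives the E-enone by E1cB dehydration, and the chromone of unit 1 is shielded from hydroxide as its electron-rich 5-phenoxide, with any reversible opening to the diketone undone by the acidic work-up.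

**Step 11**
Reactants: 18 2-{4-[3-{(2E)-3-[4-(benzyloxy)phenyl]prop-2-enoyl}-2-hydroxy-4,6-dimethoxyphenoxy]phenyl}-5-hydroxy-7-methoxy-4H-chromen-4-one
Product: 19 2-[4-(benzyloxy)phenyl]-8-[4-(5-hydroxy-7-methoxy-4-oxo-4H-chromen-2-yl)phenoxy]-5,7-dimethoxy-4H-chromen-4-one
Conditions: I2 (10 mol %), DMSO, 120 °C
Reagents that add atoms: none
Why: The iodine-catalysed oxidative cyclisation of a 2'-hydroxychalcone runs through 6-endo-trig oxa-Michael closure, α-iodination and loss of HI, with DMSO re-oxidising HI, and it can use only the free hydroxyl next to the aryloxy group because the other ortho oxygen is still methylated, which fixes the 8''-aryloxy rather than a 6''-aryloxy pattern.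

**Step 12**
Reactants: 19 2-[4-(benzyloxy)phenyl]-8-[4-(5-hydroxy-7-methoxy-4-oxo-4H-chromen-2-yl)phenoxy]-5,7-dimethoxy-4H-chromen-4-one
Product: 20 5-hydroxy-8-[4-(5-hydroxy-7-methoxy-4-oxo-4H-chromen-2-yl)phenoxy]-2-(4-hydroxyphenyl)-7-methoxy-4H-chromen-4-one (target)
Conditions: BCl3 (1 M in CH2Cl2, 6 equiv), pentamethylbenzene (3 equiv), CH2Cl2, −78 to 0 °C; ice–water
Reagents that add atoms: none
Why: In this Lewis-acid ether cleavage BCl3 bound to C4''=O removes the peri 5''-methyl group through a six-membered chelate and ionises the aryl benzyl ether, with pentamethylbenzene trapping the benzyl cation, whereas the unchelated 7- and 7''-methyl ethers and the diaryl ether persist at or below 0 °C.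

**Compound list**
1 | 2-hydroxy-4,6-dimethoxybenzaldehyde | COc1cc(O)c(C=O)c(OC)c1 | starting material
2 | 2-(benzyloxy)-4,6-dimethoxybenzaldehyde | COc1cc(OCc2ccccc2)c(C=O)c(OC)c1 | intermediate
3 | 2-(benzyloxy)-4,6-dimethoxyphenyl formate | COc1cc(OCc2ccccc2)c(OC=O)c(OC)c1 | intermediate
4 | 2-(benzyloxy)-4,6-dimethoxyphenol | COc1cc(OCc2ccccc2)c(O)c(OC)c1 | intermediate
5 | methyl 4-fluorobenzoate | COC(=O)c1ccc(F)cc1 | starting material
6 | methyl 4-[2-(benzyloxy)-4,6-dimethoxyphenoxy]benzoate | COC(=O)c1ccc(Oc2c(OC)cc(OC)cc2OCc2ccccc2)cc1 | intermediate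
7 | 4-methoxy-6-methyl-2H-pyran-2-one | COc1cc(=O)oc(C)c1 | starting material
8 | N-methoxy-N-methylacetamide | CON(C)C(C)=O | starting material
9 | 4-methoxy-6-(2-oxopropyl)-2H-pyran-2-one | COc1cc(=O)oc(CC(C)=O)c1 | intermediate
10 | 6-(4-{4-[2-(benzyloxy)-4,6-dimethoxyphenoxy]phenyl}-2,4-dioxobutyl)-4-methoxy-2H-pyran-2-one | COc1cc(=O)oc(CC(=O)CC(=O)c2ccc(Oc3c(OC)cc(OC)cc3OCc3ccccc3)cc2)c1 | intermediate
11 | methyl (2E)-9-{4-[2-(benzyloxy)-4,6-dimethoxyphenoxy]phenyl}-3-methoxy-5,7,9-trioxonon-2-enoate | COC(=O)/C=C(/OC)CC(=O)CC(=O)CC(=O)c1ccc(Oc2c(OC)cc(OC)cc2OCc2ccccc2)cc1 | intermediate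
12 | 1-{4-[2-(benzyloxy)-4,6-dimethoxyphenoxy]phenyl}-3-(2,6-dihydroxy-4-methoxyphenyl)propane-1,3-dione | COc1cc(O)c(C(=O)CC(=O)c2ccc(Oc3c(OC)cc(OC)cc3OCc3ccccc3)cc2)c(O)c1 | intermediate
13 | 2-{4-[2-(benzyloxy)-4,6-dimethoxyphenoxy]phenyl}-5-hydroxy-7-methoxy-4H-chromen-4-one | COc1cc(O)c2c(=O)cc(-c3ccc(Oc4c(OC)cc(OC)cc4OCc4ccccc4)cc3)oc2c1 | intermediate
14 | 5-hydroxy-2-[4-(2-hydroxy-4,6-dimethoxyphenoxy)phenyl]-7-methoxy-4H-chromen-4-one | COc1cc(O)c2c(=O)cc(-c3ccc(Oc4c(OC)cc(OC)cc4O)cc3)oc2c1 | intermediate
15 | 2-[4-(5-hydroxy-7-methoxy-4-oxo-4H-chromen-2-yl)phenoxy]-3,5-dimethoxyphenyl acetate | COc1cc(O)c2c(=O)cc(-c3ccc(Oc4c(OC)cc(OC)cc4OC(C)=O)cc3)oc2c1 | intermediate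
16 | 2-[4-(3-acetyl-2-hydroxy-4,6-dimethoxyphenoxy)phenyl]-5-hydroxy-7-methoxy-4H-chromen-4-one | COc1cc(O)c2c(=O)cc(-c3ccc(Oc4c(OC)cc(OC)c(C(C)=O)c4O)cc3)oc2c1 | intermediate
17 | 4-(benzyloxy)benzaldehyde | O=Cc1ccc(OCc2ccccc2)cc1 | starting material
18 | 2-{4-[3-{(2E)-3-[4-(benzyloxy)phenyl]prop-2-enoyl}-2-hydroxy-4,6-dimethoxyphenoxy]phenyl}-5-hydroxy-7-methoxy-4H-chromen-4-one | COc1cc(O)c2c(=O)cc(-c3ccc(Oc4c(OC)cc(OC)c(C(=O)/C=C/c5ccc(OCc6ccccc6)cc5)c4O)cc3)oc2c1 | intermediate
19 | 2-[4-(benzyloxy)phenyl]-8-[4-(5-hydroxy-7-methoxy-4-oxo-4H-chromen-2-yl)phenoxy]-5,7-dimethoxy-4H-chromen-4-one | COc1cc(O)c2c(=O)cc(-c3ccc(Oc4c(OC)cc(OC)c5c(=O)cc(-c6ccc(OCc7ccccc7)cc6)oc45)cc3)oc2c1 | intermediate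
20 | 5-hydroxy-8-[4-(5-hydroxy-7-methoxy-4-oxo-4H-chromen-2-yl)phenoxy]-2-(4-hydroxyphenyl)-7-methoxy-4H-chromen-4-one | COc1cc(O)c2c(=O)cc(-c3ccc(Oc4c(OC)cc(O)c5c(=O)cc(-c6ccc(O)cc6)oc45)cc3)oc2c1 | target

**Step count**
Total: 12 steps. Longest linear sequence: 11 steps (steps 1–3 and 5–12, from 1). Step 4 is the one-step side branch from 7.

**Steps most likely to fail**

Step 5. Proton transfer from the newly formed β-diketone to unreacted dianion, together with slow attack on an ester deactivated by its para aryloxy donor, may stall the acylation. The fallback replaces the Claisen acylation by aldol addition and oxidation; it sets out from 4 and 9 and returns at 10.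
- Phenol 4 is arylated with 4-fluorobenzaldehyde (K2CO3, DMF, 120 °C), a better SNAr acceptor than 5, to give 4-[2-(benzyloxy)-4,6-dimethoxyphenoxy]benzaldehyde F1.
- The dianion of 9 (LiN(i-Pr)2, 2.1 equiv, THF, −78 °C) should add quickly to F1, and the resulting alkoxide cannot quench further dianion. This gives racemic 6-(4-{4-[2-(benzyloxy)-4,6-dimethoxyphenoxy]phenyl}-4-hydroxy-2-oxobutyl)-4-methoxy-2H-pyran-2-one F2.
- Oxidation of this β-hydroxy ketone with 2-iodoxybenzoic acid (EtOAc, 75 °C) leads to 10.

Step 6. Aldol-type folding through the aryl ketone, dehydration of the trione to a pyranone, or retro-Claisen loss of the aroyl group to methoxide may compete with the Claisen closure. The fallback keeps the same C4a–C8a bond and the same reaction but carries it out earlier, on a substrate without the third ketone. It sets out from 9 and 6 and returns at 12.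
- Ketone 9 with Mg(OMe)2 in refluxing MeOH, the parent case of the recyclisation, should give 1-(2,6-dihydroxy-4-methoxyphenyl)ethan-1-one F3.
- Ester 6 is saponified (LiOH, THF–H2O) to 4-[2-(benzyloxy)-4,6-dimethoxyphenoxy]benzoic acid F4.
- F4 is converted with (COCl)2 and catalytic DMF into 4-[2-(benzyloxy)-4,6-dimethoxyphenoxy]benzoyl chloride F5.
- The lithium polyanion of F3 (LiN(SiMe3)2, 4.5 equiv, THF, −78 °C) is acylated at carbon by F5 to give 12.

Step 10. The long exposure to hydroxide may open the finished chromone of unit 1 and degrade it by retro-Claisen cleavage before the hindered, chelated methyl ketone has condensed. The fallback replaces the aldol and oxidation sequence by enolate aroylation with a non-nucleophilic base followed by dehydration. It sets out from 16, bypasses 18 and returns at 19.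
- The lithium polyanion of 16 (LiN(SiMe3)2, 5 equiv, THF, −78 °C) is C-acylated with commercial 4-(benzyloxy)benzoyl chloride. This gives 1-[4-(benzyloxy)phenyl]-3-{2-hydroxy-3-[4-(5-hydroxy-7-methoxy-4-oxo-4H-chromen-2-yl)phenoxy]-4,6-dimethoxyphenyl}propane-1,3-dione F6.
- F6 closes to 19 with catalytic p-TsOH·H2O in refluxing toluene.

**Further compounds**
F1 | step 5 | 4-[2-(benzyloxy)-4,6-dimethoxyphenoxy]benzaldehyde | COc1cc(OC)c(Oc2ccc(C=O)cc2)c(OCc2ccccc2)c1
F2 | step 5 | rac-6-(4-{4-[2-(benzyloxy)-4,6-dimethoxyphenoxy]phenyl}-4-hydroxy-2-oxobutyl)-4-methoxy-2H-pyran-2-one | COc1cc(=O)oc(CC(=O)CC(O)c2ccc(Oc3c(OC)cc(OC)cc3OCc3ccccc3)cc2)c1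
F3 | step 6 | 1-(2,6-dihydroxy-4-methoxyphenyl)ethan-1-one | COc1cc(O)c(C(C)=O)c(O)c1
F4 | step 6 | 4-[2-(benzyloxy)-4,6-dimethoxyphenoxy]benzoic acid | COc1cc(OC)c(Oc2ccc(C(=O)O)cc2)c(OCc2ccccc2)c1
F5 | step 6 | 4-[2-(benzyloxy)-4,6-dimethoxyphenoxy]benzoyl chloride | COc1cc(OC)c(Oc2ccc(C(=O)Cl)cc2)c(OCc2ccccc2)c1
F6 | step 10 | 1-[4-(benzyloxy)phenyl]-3-{2-hydroxy-3-[4-(5-hydroxy-7-methoxy-4-oxo-4H-chromen-2-yl)phenoxy]-4,6-dimethoxyphenyl}propane-1,3-dione | COc1cc(O)c2c(=O)cc(-c3ccc(Oc4c(OC)cc(OC)c(C(=O)CC(=O)c5ccc(OCc6ccccc6)cc5)c4O)cc3)oc2c1
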